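**Assumption:** Locants follow the geranylgeranyl chain (C1 = ArCH2, C3 = exocyclic-methylene carbon, C7 = quaternary ring carbon, C15 = CMe2–O), so the target is (2R,6S,7S,10R,11S,14R). Both Shi ketone enantiomers and (E)-4-chloro-3-methylbut-2-enyl acetate are taken as purchasable.

## Retrosynthetic overview

1. Final stage: one relay step from a tris(β-bromo tertiary trifluoroacetate) ("stored bromonium ions") closes the cyclohexane (C2–C7) first, then the 16-membered lactone (C15–O).
2. Each C–Br centre (C6, C10, C14) comes from a Shi epoxide opened by bromide with inversion; C11 comes directly from the epoxide; C7 and C2 follow from stereospecific anti addition through a chair.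
3. The aryl group is attached at C1 by Pd-catalysed allyl–aryl (Negishi) coupling of an allylic acetate.
4. The C20 chain comes from farnesyl phenyl sulfone plus a C5 chloro-acetate. The allylic sulfone (then the allylic acetate) switches off the neighbouring alkene, so the ent-Shi ketone epoxidises 10,11/14,15 and the Shi ketone later epoxidises 6,7.

## Route

**Step 1**
Reactants: 1, (2E,6E)-farnesyl bromide
Product: 2, (2E,6E)-farnesyl phenyl sulfone
Conditions: PhSO2Na, DMF, rt
Reagents that add atoms: sodium benzenesulfinate, [Na+].[O-]S(=O)c1ccccc1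
Why: SN2 S-alkylation of sulfinate by a primary allylic bromide is a standard sulfone synthesis and retains both E-alkenes.

**Step 2**
Reactants: 2
Product: 3, (2E,6S,7S,10S)-6,7:10,11-diepoxyfarnesyl phenyl sulfone (target locants 10S,11S,14S)
Conditions: ent-Shi ketone (L-fructose-derived, 0.4 equiv), Oxone, K2CO3, Bu4NHSO4, MeCN–DMM–aq. borate buffer pH 10.5, 0 °C
Reagents that add atoms: Oxone (potassium peroxymonosulfate), [K+].[O-]S(=O)(=O)OO
Why: Shi asymmetric epoxidation (chiral dioxirane, spiro transition state) oxidises the two electron-rich trisubstituted alkenes on the face giving S,S/S epoxides, while the alkene next to the electron-withdrawing allylic sulfone is left untouched.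

**Step 3**
Reactants: 3; 4, (E)-4-chloro-3-methylbut-2-en-1-yl acetate
Product: 5, (2E,6E,10S,11S,14S)-10,11:14,15-diepoxy-5-(phenylsulfonyl)geranylgeranyl acetate (C5 epimers)
Conditions: n-BuLi, THF, −78 °C; then 4, −78 → −30 °C
Reagents that add atoms: none (all atoms from 3 and 4)
Why: Alkylation of an α-sulfonyl allyl carbanion with an allylic chloride (Julia-type isoprenoid coupling) forms C4–C5 with the 2E geometry of 4 retained; the temporary C5 centre is uncontrolled and is removed in Step 4.

**Step 4**
Reactants: 5
Product: 6, (2E,6E,10S,11S,14S)-10,11:14,15-diepoxygeranylgeraniol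
Conditions: LiBHEt3 (3 equiv), THF, −78 °C; then PdCl2(dppp) (5 mol %), −78 → 0 °C
Reagents that add atoms: none
Why: Hydride first cleaves the acetate to an alkoxide that Pd cannot ionise, then Pd-catalysed reductive desulfonylation delivers hydride to the less substituted π-allyl terminus (C5), restoring the 6E-alkene; the hindered trisubstituted epoxides survive at ≤0 °C.

**Step 5**
Reactants: 6
Product: 7, (2E,6E,10S,11S,14S)-10,11:14,15-diepoxygeranylgeranyl acetate
Conditions: Ac2O, pyridine, DMAP (cat.), CH2Cl2, 0 °C
Reagents that add atoms: acetic anhydride, CC(=O)OC(C)=O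
Why: Simple acylation; the allylic acetate deactivates the 2,3-alkene for Step 6 and is the leaving group for Step 8.

**Step 6**
Reactants: 7
Product: 8, (2E,6R,7R,10S,11S,14S)-6,7:10,11:14,15-triepoxygeranylgeranyl acetate
Conditions: Shi ketone (D-fructose-derived, 0.3 equiv), Oxone (1.6 equiv), K2CO3, Bu4NHSO4, MeCN–DMM–buffer pH 10.5, 0 °C
Reagents that add atoms: Oxone, [K+].[O-]S(=O)(=O)OO
Why: A second Shi epoxidation with the opposite catalyst enantiomer gives the 6R,7R epoxide under catalyst control; the 6,7-alkene reacts in preference to the acetate-deactivated 2,3-alkene, as in 6,7-selective epoxidation of geranyl acetate.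

**Step 7**
Reactants: 9, tert-butyl 4-hydroxybenzoate
Product: 10, tert-butyl 4-acetoxy-3-iodobenzoate
Conditions: NIS (1.0 equiv), TFA (5 mol %), MeCN, rt; then Ac2O, Et3N, DMAP (one pot)
Reagents that add atoms: N-iodosuccinimide, O=C1CCC(=O)N1I; acetic anhydride, CC(=O)OC(C)=O
Why: Electrophilic iodination goes ortho to the phenol (para is blocked), and in-situ acetylation gives an electron-poor aryl iodide whose oxygen can no longer act as a nucleophile.

**Step 8**
Reactants: 8; 10
Product: 11, tert-butyl 4-acetoxy-3-[(2E,6R,7R,10S,11S,14S)-6,7:10,11:14,15-triepoxy-3,7,11,15-tetramethylhexadec-2-en-1-yl]benzoate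
Conditions: 10, Zn dust, LiCl, THF, 40 °C (ArZnI·LiCl); then 8, Pd(PPh3)4 (5 mol %), THF, 25 °C
Reagents that add atoms: none (all atoms from 8 and 10)
Why: Negishi allyl–aryl coupling of an allylic acetate couples at the unhindered π-allyl terminus with retention of the E-alkene; the ester, aryl acetate and non-allylic epoxides tolerate the neutral arylzinc.

**Step 9**
Reactants: 11
Product: 12, tert-butyl 4-acetoxy-3-[(2E,6S,7R,10R,11S,14R)-6,10,14-tribromo-7,11,15-trihydroxy-3,7,11,15-tetramethylhexadec-2-en-1-yl]benzoate
Conditions: Li2NiBr4 (6 equiv), THF, 0 °C → rt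
Reagents that add atoms: dilithium tetrabromonickelate, [Li+].[Li+].[Ni+2].[Br-].[Br-].[Br-].[Br-]
Why: Soft bromide opens each trisubstituted epoxide by SN2 at the secondary carbon with inversion, giving 6S, 10R and 14R bromides and leaving the tertiary C–O centres (7R, 11S) intact; excess bromide under non-acidic conditions outruns hydroxy-epoxide cyclisation.

**Step 10**
Reactants: 12
Product: 13, the 7,11,15-tris(trifluoroacetate) of 12
Conditions: TFAA (6 equiv), pyridine (10 equiv), CH2Cl2, −20 → 0 °C
Reagents that add atoms: trifluoroacetic anhydride, O=C(OC(=O)C(F)(F)F)C(F)(F)F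
Why: Trifluoroacetylation of the tertiary alcohols removes them as nucleophiles (no bromo-etherification later) and turns each bromohydrin into a latent bromonium ion with a good leaving group.

**Step 11**
Reactants: 13
Product: 14, O-acetyl-11-O-trifluoroacetyl-bromophycolide H
Conditions: Sc(OTf)3 (0.5 equiv), 2,6-di-tert-butyl-4-methylpyridine (4 equiv), HFIP–CH2Cl2 (1:4), 1 mM, −20 → 25 °C
Reagents that add atoms: none
Why: Proposed new method: Lewis-acid/HFIP-assisted ionisation of each β-bromo tertiary trifluoroacetate with bromine participation regenerates the configurationally defined bromonium ion reversibly (trifluoroacetate return is stereoretentive). The 6,7-ion is trapped at once by the 2,3-alkene through a chair (anti addition sets 7S and 2R; the hindered base removes a C3-methyl proton to give the exocyclic alkene). The 14,15-ion is then captured at C15 by the tert-butyl ester carbonyl with loss of isobutylene to close the 16-membered lactone, while the 10,11-ion can only form a strained 12-membered meta-bridged ring and reverts to the C11 trifluoroacetate. Closest known reactions are enantiospecific bromonium generation from bromohydrin derivatives with intramolecular O- or alkene capture, bromonium polyene cyclisation, and halo-macrolactonisation of alkenoic acids and tert-butyl esters.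

**Step 12**
Reactants: 14
Product: 15, bromophycolide H
Conditions: NH3 (2 M in MeOH), 0 °C
Reagents that add atoms: none
Why: Mild ammonolysis cleaves the aryl acetate and the activated C11 trifluoroacetate without the alkoxide base that would close the bromohydrin to an epoxide; the hindered tertiary benzoate lactone and neopentyl-type bromides are unaffected.

## Compound list

1 | (2E,6E)-farnesyl bromide | BrC/C=C(\C)CC/C=C(\C)CCC=C(C)C | starting material
2 | (2E,6E)-farnesyl phenyl sulfone | O=S(=O)(C/C=C(\C)CC/C=C(\C)CCC=C(C)C)c1ccccc1 | intermediate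
3 | (2E,6S,7S,10S)-6,7:10,11-diepoxyfarnesyl phenyl sulfone | O=S(=O)(C/C=C(\C)CC[C@@H]1O[C@@]1(C)CC[C@@H]1OC1(C)C)c1ccccc1 | intermediate
4 | (E)-4-chloro-3-methylbut-2-en-1-yl acetate | CC(=O)OC/C=C(\C)CCl | starting material
5 | (2E,6E,10S,11S,14S)-10,11:14,15-diepoxy-5-(phenylsulfonyl)geranylgeranyl acetate (C5 epimers) | CC(=O)OC/C=C(\C)CC(S(=O)(=O)c1ccccc1)/C=C(\C)CC[C@@H]1O[C@@]1(C)CC[C@@H]1OC1(C)C | intermediate
6 | (2E,6E,10S,11S,14S)-10,11:14,15-diepoxygeranylgeraniol | OC/C=C(\C)CC/C=C(\C)CC[C@@H]1O[C@@]1(C)CC[C@@H]1OC1(C)C | intermediate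
7 | (2E,6E,10S,11S,14S)-10,11:14,15-diepoxygeranylgeranyl acetate | CC(=O)OC/C=C(\C)CC/C=C(\C)CC[C@@H]1O[C@@]1(C)CC[C@@H]1OC1(C)C | intermediate
8 | (2E,6R,7R,10S,11S,14S)-6,7:10,11:14,15-triepoxygeranylgeranyl acetate | CC(=O)OC/C=C(\C)CC[C@H]1O[C@]1(C)CC[C@@H]1O[C@@]1(C)CC[C@@H]1OC1(C)C | intermediate
9 | tert-butyl 4-hydroxybenzoate | CC(C)(C)OC(=O)c1ccc(O)cc1 | starting material
10 | tert-butyl 4-acetoxy-3-iodobenzoate | CC(=O)Oc1ccc(cc1I)C(=O)OC(C)(C)C | intermediate
11 | tert-butyl 4-acetoxy-3-[(2E,6R,7R,10S,11S,14S)-6,7:10,11:14,15-triepoxy-3,7,11,15-tetramethylhexadec-2-enyl]benzoate | CC(=O)Oc1ccc(cc1C/C=C(\C)CC[C@H]1O[C@]1(C)CC[C@@H]1O[C@@]1(C)CC[C@@H]1OC1(C)C)C(=O)OC(C)(C)C | intermediate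
12 | tert-butyl 4-acetoxy-3-[(2E,6S,7R,10R,11S,14R)-6,10,14-tribromo-7,11,15-trihydroxy-3,7,11,15-tetramethylhexadec-2-enyl]benzoate | CC(=O)Oc1ccc(cc1C/C=C(\C)CC[C@H](Br)[C@](C)(O)CC[C@@H](Br)[C@@](C)(O)CC[C@@H](Br)C(C)(C)O)C(=O)OC(C)(C)C | intermediate
13 | 7,11,15-tris(trifluoroacetate) of 12 | CC(=O)Oc1ccc(cc1C/C=C(\C)CC[C@H](Br)[C@](C)(OC(=O)C(F)(F)F)CC[C@@H](Br)[C@@](C)(OC(=O)C(F)(F)F)CC[C@@H](Br)C(C)(C)OC(=O)C(F)(F)F)C(=O)OC(C)(C)C | intermediate
14 | O-acetyl-11-O-trifluoroacetyl-bromophycolide H | C=C1CC[C@H](Br)[C@@]2(C)CC[C@@H](Br)[C@@](C)(OC(=O)C(F)(F)F)CC[C@@H](Br)C(C)(C)OC(=O)c3ccc(OC(C)=O)c(c3)C[C@H]12 | intermediate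
15 | bromophycolide H | C=C1CC[C@H](Br)[C@@]2(C)CC[C@@H](Br)[C@@](C)(O)CC[C@@H](Br)C(C)(C)OC(=O)c3ccc(O)c(c3)C[C@H]12 | target

## Step count and risks

Total steps: 12. Longest linear sequence: 11 (Steps 1–6, 8–12).

Steps most likely to fail:

1. **Step 11 (proposed new relay carbocyclisation/macrolactonisation).** Likely failures are proton loss from the C11/C15 ions to allylic bromides, endocyclic alkene isomers at C3, and slow 16-ring capture. Fallback with known chemistry: omit Step 6 and carry the benzoate as an allyl ester. Close the ring with a stoichiometric bromonium reagent (BDSB-type) on the 2,3/6,7-diene and separate the ring diastereomers. Then methanolyse the trifluoroacetates, release the acid with Pd(0), and close the lactone onto the C15 alcohol by Yamaguchi or Shiina (MNBA) macrolactonisation at high dilution.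
2. **Step 9 (triple bromide opening).** Risks are attack at the tertiary carbons and tetrahydrofuran formation from a newly freed C7 or C11 hydroxyl onto a neighbouring epoxide. Fallback: open only the two East epoxides on alcohol 6, cap them as trifluoroacetates, and set the West bromide instead by a catalyst-controlled enantioselective bromocyclisation of the 2,3/6,7-diene after arylation.
3. **Step 4 (reductive desulfonylation beside two epoxides).** Hydride may open the epoxides. Fallback: avoid sulfone chemistry and build C1–C4 on bis-epoxyfarnesyl bromide by acetoacetate dianion alkylation, Z-enol phosphate formation, Me2CuLi and DIBAL (Weiler sequence) to reach 6.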